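Remark: locants without primes and with one prime refer to flavone unit X (the unit whose ring B carries the ether oxygen), locants with two and three primes to unit Y (the unit substituted at C6''). Compounds 1, 2, 6 and 8 are taken as purchased, and 4 is drawn as its keto tautomer (it is enolised, so its C2 is not a defined stereocentre).

## Structural features

The target is a biflavone ether of the hinokiflavone type: two 2-aryl-4H-chromen-4-one units joined by one diaryl ether oxygen that runs from C4' of ring B of unit X to C6'' of ring A of unit Y. Unit X carries 5-OH and 7-OMe; unit Y carries 5''-OH, 7''-OMe and a free 4'''-OH. There is no stereocentre, and the diaryl ether is not a configurationally stable axis, so no stereochemistry has to be set. Ring A of unit Y is the congested part: C4a'' (acyl), C5'' (OH), C6'' (OAr), C7'' (OMe) and C8a'' (O1'') are substituted and only C8'' bears hydrogen, so the ether oxygen sits on an electron-rich carbon between two ortho oxygen substituents. The position of that oxygen is a second problem, because C6'' and C8'' are both activated sites of a 5,7-dioxygenated ring and 6-substituted 5-hydroxyflavones can pass into their 8-isomers by acid-induced opening and reclosure of the pyranone (Wessely–Moser rearrangement). Fragile groups are the two 4-pyranone rings (opened by hot hydroxide or alkoxide), the aryl methyl ethers (Lewis acids) and the three phenols, of which two are chelated to a C4 carbonyl and one (4'''-OH) is free. The real difficulty is therefore the C6''–O bond together with the certainty that it is at C6''. The key step exploits that C6'' lies between two oxygen-bearing carbons (C5'' and C7'') of a phloroglucinol-type ring fused to a pyranone: C6''–C7'' can enter as the O–CH2–C(=O) unit of an aryloxyacetate, C5'' as an ester on C3 of a preformed 4-pyranone, and C8'' as the 2-methyl group of that pyranone.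

## Logic of the disconnections

13 to 12: the O4'''–CH2Ph bond is cut. The free 4'''-OH is the only non-chelated phenol that must stay unmethylated, so it is carried as a benzyl ether through the base steps. The gain is chemoselectivity in every earlier step. The demand is a debenzylation that spares two chromone C2=C3 bonds and avoids hot acid.

12 to 11: the O7''–CH3 bond is cut. The ring construction delivers C7'' as a free phenol, and of the three phenols in 11 it is the only one not chelated to a carbonyl. The gain is that the ring-forming step need not distinguish O5'' from O7''. The demand is a mono-methylation controlled by acidity.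

11 to 5 and 9 (through 10): the bonds C7''–C8'' and C5''–C6'' of ring A of unit Y are cut; this is the key disconnection. In one sentence, ring A of unit Y is annulated onto the 2-methyl-4-pyranone-3-carboxylate 5 by a tandem lateral Claisen/Dieckmann condensation with the aryloxyacetate 9. The ether carbon C6'' becomes an sp3 O–CH2 carbon, so the hindered aryl C–O bond is never made by coupling, and O1''–C8a'' exists beforehand, so the aryloxy group can only end at C6''. The gain is that the pentasubstituted ring disappears and the molecule falls into two halves of similar size. The demand is that the lateral anion of 5 acylates at carbon with the ester of 9 and that ring closure goes through carbon, not oxygen.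

9 to 7 and 8: the O4'–CH2 bond is cut. This is an SN2 etherification of an unhindered phenol at a primary carbon. The gain is that the future diaryl ether oxygen is attached under the mildest possible conditions. The demand is that the chelated 5-OH stays untouched.

7 to 6: the O7–CH3 bond is cut. 6 is a bulk natural product that already holds the complete unit X. The demand is selective methylation of the most acidic phenol.

5 to 4: the O1–C6 bond of the pyranone is cut and the C5=C6 unsaturation is removed. This is the oxidative cyclisation of an enolised cinnamoyl ketone, as in flavone synthesis. The gain is an open-chain tricarbonyl precursor. The demand is that only the acetyl enol oxygen can close, which places the ester next to the methyl group.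

4 to 1 and 2 (through 3): the bond between C2 of the acetoacetate and the cinnamoyl carbonyl is cut. This is a C-acylation of a β-keto ester. The gain is two purchased materials. The demand is C- over O-acylation.

## Other disconnections considered

Alternative 1: cut the diaryl ether bond O–C4' (or O–C6''), the disconnection that comes to mind first. The forward key step would be an SNAr or Ullmann coupling of the hindered phenol A1 with the 4'-fluoroflavone A2 to give A3, followed by double 5-O-demethylation and debenzylation. The chosen plan is preferred for three reasons. The nucleophilic oxygen of A1 is flanked by two methoxy groups on an electron-rich ring, so forcing conditions would be needed. A1 needs its own multistep synthesis in which the 6-oxygen must be placed and told apart from the 8-position. The end game would require Lewis-acid cleavage of two 5-OMe groups in the presence of two 7-OMe groups and a benzyl ether, with the Wessely–Moser pathway open.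

Alternative 2: cut C5''–C4a'' and C8''–C8a'' (electrocyclic benzannulation from a four-membered ring). The forward key step would be a Pd(PPh3)4-catalysed Stille coupling of the chlorocyclobutenone A4 with the stannylpyranone A5 to A6, then thermal 4π-opening to a dienylketene, 6π-closure onto the pyranone C5=C6 bond and tautomerisation, which would give 12 directly. The chosen plan is preferred because A4 would have to be derived from squaric acid through several selective carbonyl manipulations in which the aryloxy group is a vinylogous ester leaving group. A5 needs a 6-metalated 4-pyranone, and the sequence is longer and uses stoichiometric tin.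

Alternative 3: cut C7''–C8'' and C5''–C4a'' (a 3+3 double Claisen). The forward key step would be acylation of the lateral anion of the methylpyranone A8 with the aryloxymalonate A7, then closure of the pyranone α-carbon onto the second ester, which would give 11. The chosen plan is preferred because the malonate C–H of A7 is far more acidic than the methyl group of A8 and would quench the anion by proton transfer. The second bond would also need the pyranone α-carbon to attack an ester that is part of a β-keto ester enolate. The 4+2 partition keeps the acidic C–H away from the electrophile and closes the ring in an established Dieckmann mode, at the same step count.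

Key step: step 5

## Route

Step 1
Reactants: 1 (2E)-3-[4-(benzyloxy)phenyl]prop-2-enoic acid; 2 ethyl 3-oxobutanoate
Product: 4 ethyl (4E)-2-acetyl-5-[4-(benzyloxy)phenyl]-3-oxopent-4-enoate, via 4-(benzyloxy)cinnamoyl chloride 3 (not isolated)
Conditions: (COCl)2, DMF (cat.), CH2Cl2, 0 → 23 °C; concentrate; then 2, MgCl2, pyridine, CH2Cl2, 0 → 23 °C; 1 M HCl
Reagents that add atoms: none
Why: Acid chloride formation, then soft-enolisation C-acylation of the magnesium chelate of the β-keto ester (Claisen-type C-acylation); chelation directs the acyl group to carbon and holds the tricarbonyl product as its enolate until acidic work-up.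

Step 2
Reactants: 4 ethyl (4E)-2-acetyl-5-[4-(benzyloxy)phenyl]-3-oxopent-4-enoate
Product: 5 ethyl 6-[4-(benzyloxy)phenyl]-2-methyl-4-oxo-4H-pyran-3-carboxylate
Conditions: I2 (10 mol%), DMSO, 130 °C
Reagents that add atoms: none
Why: The acetyl enol should add 6-endo (oxa-Michael) to the cinnamoyl β-carbon and the dihydropyranone is dehydrogenated by iodine with DMSO as terminal oxidant, the oxidative cyclisation that converts 2'-hydroxychalcones into flavones; only the acetyl enol oxygen can reach the β-carbon, so the ester ends at C3 next to the 2-methyl group.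

Step 3
Reactants: 6 apigenin (5,7-dihydroxy-2-(4-hydroxyphenyl)-4H-chromen-4-one)
Product: 7 genkwanin (5-hydroxy-2-(4-hydroxyphenyl)-7-methoxy-4H-chromen-4-one)
Conditions: MeI (1.05 equiv), K2CO3 (1.1 equiv), DMF, 0 → 23 °C
Reagents that add atoms: iodomethane, CI
Why: Williamson methylation under acidity control: the 7-OH is a vinylogous acid para to the C4 carbonyl and the most acidic phenol, the 5-OH is hydrogen-bonded to the carbonyl and the 4'-OH is less acidic, so one equivalent of base and electrophile should methylate O7 preferentially.

Step 4
Reactants: 7 genkwanin; 8 methyl bromoacetate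
Product: 9 methyl 2-[4-(5-hydroxy-7-methoxy-4-oxo-4H-chromen-2-yl)phenoxy]acetate
Conditions: 8 (1.2 equiv), K2CO3 (1.5 equiv), acetone, 56 °C
Reagents that add atoms: none
Why: Williamson etherification (SN2 at a primary α-halo ester) of the only non-chelated phenol; the bond between the future ether oxygen and the future C6'' is made here on an sp3 carbon without steric demand.

Step 5
Reactants: 5 ethyl 6-[4-(benzyloxy)phenyl]-2-methyl-4-oxo-4H-pyran-3-carboxylate; 9 methyl 2-[4-(5-hydroxy-7-methoxy-4-oxo-4H-chromen-2-yl)phenoxy]acetate
Product: 11 2-[4-(benzyloxy)phenyl]-5,7-dihydroxy-6-[4-(5-hydroxy-7-methoxy-4-oxo-4H-chromen-2-yl)phenoxy]-4H-chromen-4-one, via 2-oxopropyl pyranone ester 10 (not isolated)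
Conditions: 5 (1.2 equiv), LiN(SiMe3)2 (1.25 equiv), THF, −78 °C; add 9 pre-treated with LiN(SiMe3)2 (1.0 equiv), −78 → 23 °C; then Mg(OMe)2 (4 equiv), MeOH, 65 °C; 1 M HCl
Reagents that add atoms: none
Why: LiN(SiMe3)2 removes a proton from the 2-methyl group of 5, which is vinylogous to both the C4 ketone and the C3 ester, and the resulting trienolate attacks the ester carbonyl of the lithium phenoxide of 9 (Claisen condensation, C8''–C7'' bond); the methoxide released deprotonates the doubly activated CH2 of 10 and makes the acyl transfer irreversible. In methanolic Mg(OMe)2, proton exchange makes the α-aryloxy enolate of 10 available, whose carbon (future C6'') attacks the ring ester (future C5'') in a 6-(enolendo)-exo-trig Dieckmann-type closure of ring A; loss of ethoxide and enolisation give the phloroglucinol ring as a chelated magnesium phenoxide, an aromatic sink. The closest known reaction types are the acylation of lateral anions of 2-methyl-4-pyranones and o-toluates followed by aromatising Dieckmann closure to 1,3-dihydroxyarenes, and the Mg(OMe)2-induced recyclisation of pyrano[4,3-b]pyran-4,5-diones to 5,7-dihydroxychromones, which passes through the same kind of 2-(2-oxoalkyl)-4-pyranone-3-carboxylate. No stereocentre is formed. The union needs the anion of 5 not to be quenched: the OCH2 group of 9 is much less acidic than the methyl group of 5, the 5-OH of 9 is deprotonated beforehand, and the α-oxygen activates the ester of 9. The closure needs carbon rather than oxygen attack: attack by the enolate oxygen would give a lactone that methoxide reopens, whereas carbon attack is made irreversible by aromatisation, and the magnesium ion favours the Claisen mode by chelating the keto ester. The position of the ether is fixed by connectivity, since O1''–C8a'' exists before ring A and the OCH2 carbon lies between the two carbonyl-derived carbons, so only the 6''-aryloxy isomer can form. The chromone of 9 is shielded from conjugate addition as its 5-phenoxide, and the pyranone of 10 is shielded from methoxide as its enolate.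

Step 6
Reactants: 11 2-[4-(benzyloxy)phenyl]-5,7-dihydroxy-6-[4-(5-hydroxy-7-methoxy-4-oxo-4H-chromen-2-yl)phenoxy]-4H-chromen-4-one
Product: 12 2-[4-(benzyloxy)phenyl]-5-hydroxy-6-[4-(5-hydroxy-7-methoxy-4-oxo-4H-chromen-2-yl)phenoxy]-7-methoxy-4H-chromen-4-one
Conditions: MeI (1.2 equiv), K2CO3 (1.5 equiv), DMF, 23 °C
Reagents that add atoms: iodomethane, CI
Why: Williamson methylation; the 5-OH and 5''-OH are chelated to the C4 carbonyls (the latter also flanked by the aryloxy group), so the 7''-OH, again the vinylogous acid, should be the only phenol deprotonated by carbonate at room temperature.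

Step 7
Reactants: 12 2-[4-(benzyloxy)phenyl]-5-hydroxy-6-[4-(5-hydroxy-7-methoxy-4-oxo-4H-chromen-2-yl)phenoxy]-7-methoxy-4H-chromen-4-one
Product: 13 5-hydroxy-6-[4-(5-hydroxy-7-methoxy-4-oxo-4H-chromen-2-yl)phenoxy]-2-(4-hydroxyphenyl)-7-methoxy-4H-chromen-4-one
Conditions: H2 (1 atm), 10% Pd/C, THF–MeOH, 23 °C
Reagents that add atoms: none
Why: Catalytic hydrogenolysis of the benzyl aryl ether; the aryl methyl ethers, the diaryl ether and the chromone C2=C3 bonds should survive at one atmosphere and room temperature if hydrogen uptake is stopped after one equivalent, and no acid is used that could trigger a Wessely–Moser rearrangement.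

## Compound list

1 | (2E)-3-[4-(benzyloxy)phenyl]prop-2-enoic acid | OC(=O)/C=C/c1ccc(OCc2ccccc2)cc1 | starting material
2 | ethyl 3-oxobutanoate | CCOC(=O)CC(C)=O | starting material
3 | (2E)-3-[4-(benzyloxy)phenyl]prop-2-enoyl chloride | ClC(=O)/C=C/c1ccc(OCc2ccccc2)cc1 | intermediate
4 | ethyl (4E)-2-acetyl-5-[4-(benzyloxy)phenyl]-3-oxopent-4-enoate | CCOC(=O)C(C(C)=O)C(=O)/C=C/c1ccc(OCc2ccccc2)cc1 | intermediate
5 | ethyl 6-[4-(benzyloxy)phenyl]-2-methyl-4-oxo-4H-pyran-3-carboxylate | CCOC(=O)c1c(C)oc(-c2ccc(OCc3ccccc3)cc2)cc1=O | intermediate
6 | apigenin, 5,7-dihydroxy-2-(4-hydroxyphenyl)-4H-chromen-4-one | O=c1cc(-c2ccc(O)cc2)oc2cc(O)cc(O)c12 | starting material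
7 | genkwanin, 5-hydroxy-2-(4-hydroxyphenyl)-7-methoxy-4H-chromen-4-one | COc1cc(O)c2c(=O)cc(-c3ccc(O)cc3)oc2c1 | intermediate
8 | methyl bromoacetate | COC(=O)CBr | starting material
9 | methyl 2-[4-(5-hydroxy-7-methoxy-4-oxo-4H-chromen-2-yl)phenoxy]acetate | COC(=O)COc1ccc(-c2cc(=O)c3c(O)cc(OC)cc3o2)cc1 | intermediate
10 | ethyl 6-[4-(benzyloxy)phenyl]-2-{3-[4-(5-hydroxy-7-methoxy-4-oxo-4H-chromen-2-yl)phenoxy]-2-oxopropyl}-4-oxo-4H-pyran-3-carboxylate | CCOC(=O)c1c(CC(=O)COc2ccc(-c3cc(=O)c4c(O)cc(OC)cc4o3)cc2)oc(-c2ccc(OCc3ccccc3)cc2)cc1=O | intermediate
11 | 2-[4-(benzyloxy)phenyl]-5,7-dihydroxy-6-[4-(5-hydroxy-7-methoxy-4-oxo-4H-chromen-2-yl)phenoxy]-4H-chromen-4-one | COc1cc(O)c2c(=O)cc(-c3ccc(Oc4c(O)cc5oc(-c6ccc(OCc7ccccc7)cc6)cc(=O)c5c4O)cc3)oc2c1 | intermediate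
12 | 2-[4-(benzyloxy)phenyl]-5-hydroxy-6-[4-(5-hydroxy-7-methoxy-4-oxo-4H-chromen-2-yl)phenoxy]-7-methoxy-4H-chromen-4-one | COc1cc(O)c2c(=O)cc(-c3ccc(Oc4c(OC)cc5oc(-c6ccc(OCc7ccccc7)cc6)cc(=O)c5c4O)cc3)oc2c1 | intermediate
13 | 5-hydroxy-6-[4-(5-hydroxy-7-methoxy-4-oxo-4H-chromen-2-yl)phenoxy]-2-(4-hydroxyphenyl)-7-methoxy-4H-chromen-4-one | COc1cc(O)c2c(=O)cc(-c3ccc(Oc4c(OC)cc5oc(-c6ccc(O)cc6)cc(=O)c5c4O)cc3)oc2c1 | target

## Step count and least certain steps

Total: 7 steps. Longest linear sequence: 5 steps (steps 1, 2, 5, 6, 7; the branch through steps 3 and 4 is equally long).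

Step 5 (key step). The most likely failure is that the union stalls. The trienolate of 5 is a stabilised and therefore sluggish nucleophile, so acyl transfer from the ester of 9 may be slow, and proton transfer from the OCH2 group of 9 or self-condensation of 5 may compete. In the second stage, oxygen attack (lactonisation) or methoxide-induced opening of a pyranone ring may compete with the carbon closure. Fallback (sets out from 5, comes back at 10): the lithium trienolate of 5 is acylated with 2-chloro-N-methoxy-N-methylacetamide, a small electrophile that can be used in excess and whose tetrahedral chelate prevents over-reaction, to give the chloromethyl ketone ethyl 6-[4-(benzyloxy)phenyl]-2-(3-chloro-2-oxopropyl)-4-oxo-4H-pyran-3-carboxylate F1. The ether is then made by SN2 displacement of the α-chloro ketone with the 4'-phenoxide of 7 (Cs2CO3, DMF, 0 °C), which gives 10 as an isolated compound, and 10 is closed to 11 with Mg(OMe)2 in methanol as in step 5. The union thus becomes a C–O alkylation and the Claisen step no longer involves the precious ester 9.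

Step 2. The likely failure is retro-Claisen loss of the acetyl group from the tricarbonyl compound in hot DMSO containing HI, or incomplete dehydrogenation of the dihydropyranone. Fallback (sets out from 2, comes back at 5): 2 is condensed with pyrrolidine to the enamine ethyl (2E)-3-(pyrrolidin-1-yl)but-2-enoate F2. 4-(Benzyloxy)benzoyl chloride acylates Meldrum's acid (pyridine, CH2Cl2) to 5-{[4-(benzyloxy)phenyl](hydroxy)methylidene}-2,2-dimethyl-1,3-dioxane-4,6-dione F3. Heating F3 in toluene releases the aroylketene 3-[4-(benzyloxy)phenyl]-3-oxoprop-1-en-1-one F4, which adds to F2 in a 4+2 sense (ketene carbon to the enamine α-carbon, ketone oxygen to the amino carbon) and loses pyrrolidine to give 5 without any oxidation step.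

Step 3. The likely failure is over-methylation at O4' once part of the 7-phenoxide has reacted, because the acidity gap between the 7-OH and the 4'-OH is moderate. Fallback (sets out from 6, comes back at 7): peracetylation (Ac2O, pyridine) to 4-[5,7-bis(acetyloxy)-4-oxo-4H-chromen-2-yl]phenyl acetate F5. The most electrophilic 7-O-acetyl group alone is removed with thiophenol/imidazole to give 4-[5-(acetyloxy)-7-hydroxy-4-oxo-4H-chromen-2-yl]phenyl acetate F6. Mitsunobu methylation of the single free phenol (MeOH, PPh3, diisopropyl azodicarboxylate) gives 4-[5-(acetyloxy)-7-methoxy-4-oxo-4H-chromen-2-yl]phenyl acetate F7, and methanolysis of both acetates (K2CO3, MeOH) gives 7.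

Step 7. The likely failure is over-reduction of a chromone C2=C3 bond to the flavanone, or slow hydrogenolysis caused by poor solubility of the biflavone. Fallback (sets out from 12, comes back at 13): Lewis-acid dealkylation with BCl3 and pentamethylbenzene as benzyl cation scavenger in CH2Cl2 at −78 °C. This non-reductive cleavage leaves the C2=C3 bonds untouched and is too cold for attack on the methyl ethers or for ring opening; it makes no new compound.

## Further compounds

F1 | step 5 | ethyl 6-[4-(benzyloxy)phenyl]-2-(3-chloro-2-oxopropyl)-4-oxo-4H-pyran-3-carboxylate | CCOC(=O)c1c(CC(=O)CCl)oc(-c2ccc(OCc3ccccc3)cc2)cc1=O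
F2 | step 2 | ethyl (2E)-3-(pyrrolidin-1-yl)but-2-enoate | CCOC(=O)/C=C(\C)N1CCCC1
F3 | step 2 | 5-{[4-(benzyloxy)phenyl](hydroxy)methylidene}-2,2-dimethyl-1,3-dioxane-4,6-dione | CC1(C)OC(=O)C(=C(O)c2ccc(OCc3ccccc3)cc2)C(=O)O1
F4 | step 2 | 3-[4-(benzyloxy)phenyl]-3-oxoprop-1-en-1-one | O=C=CC(=O)c1ccc(OCc2ccccc2)cc1
F5 | step 3 | 4-[5,7-bis(acetyloxy)-4-oxo-4H-chromen-2-yl]phenyl acetate | CC(=O)Oc1ccc(-c2cc(=O)c3c(OC(C)=O)cc(OC(C)=O)cc3o2)cc1
F6 | step 3 | 4-[5-(acetyloxy)-7-hydroxy-4-oxo-4H-chromen-2-yl]phenyl acetate | CC(=O)Oc1ccc(-c2cc(=O)c3c(OC(C)=O)cc(O)cc3o2)cc1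
F7 | step 3 | 4-[5-(acetyloxy)-7-methoxy-4-oxo-4H-chromen-2-yl]phenyl acetate | COc1cc(OC(C)=O)c2c(=O)cc(-c3ccc(OC(C)=O)cc3)oc2c1
F0 | step 7 | none | none
A1 | alternative 1 | 2-[4-(benzyloxy)phenyl]-6-hydroxy-5,7-dimethoxy-4H-chromen-4-one | COc1cc2oc(-c3ccc(OCc4ccccc4)cc3)cc(=O)c2c(OC)c1O
A2 | alternative 1 | 2-(4-fluorophenyl)-5,7-dimethoxy-4H-chromen-4-one | COc1cc(OC)c2c(=O)cc(-c3ccc(F)cc3)oc2c1
A3 | alternative 1 | 2-[4-(benzyloxy)phenyl]-6-[4-(5,7-dimethoxy-4-oxo-4H-chromen-2-yl)phenoxy]-5,7-dimethoxy-4H-chromen-4-one | COc1cc(OC)c2c(=O)cc(-c3ccc(Oc4c(OC)cc5oc(-c6ccc(OCc7ccccc7)cc6)cc(=O)c5c4OC)cc3)oc2c1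
A4 | alternative 2 | 4-chloro-2-[4-(5-hydroxy-7-methoxy-4-oxo-4H-chromen-2-yl)phenoxy]-3-methoxycyclobut-2-en-1-one | COC1=C(Oc2ccc(-c3cc(=O)c4c(O)cc(OC)cc4o3)cc2)C(=O)C1Cl
A5 | alternative 2 | 2-[4-(benzyloxy)phenyl]-6-(tributylstannyl)-4H-pyran-4-one | CCCC[Sn](CCCC)(CCCC)c1cc(=O)cc(-c2ccc(OCc3ccccc3)cc2)o1
A6 | alternative 2 | 4-{6-[4-(benzyloxy)phenyl]-4-oxo-4H-pyran-2-yl}-2-[4-(5-hydroxy-7-methoxy-4-oxo-4H-chromen-2-yl)phenoxy]-3-methoxycyclobut-2-en-1-one | COC1=C(Oc2ccc(-c3cc(=O)c4c(O)cc(OC)cc4o3)cc2)C(=O)C1c1cc(=O)cc(-c2ccc(OCc3ccccc3)cc2)o1
A7 | alternative 3 | dimethyl 2-[4-(5-hydroxy-7-methoxy-4-oxo-4H-chromen-2-yl)phenoxy]propanedioate | COC(=O)C(Oc1ccc(-c2cc(=O)c3c(O)cc(OC)cc3o2)cc1)C(=O)OC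
A8 | alternative 3 | 2-[4-(benzyloxy)phenyl]-6-methyl-4H-pyran-4-one | Cc1cc(=O)cc(-c2ccc(OCc3ccccc3)cc2)o1
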